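## Plan

- **Cuts:** the C5 methylene is traced back to a menthyl acetal carbon and the C7 methylene to a dithiane carbon. C4–C7 and C3–C7' are then cut together, leaving a butenolide, an aryl dithiane and a benzyl bromide.
- **Enabling feature:** in the γ-lactone ring (O1, C2 carbonyl, C3, C4, C5), the adjacent carbons C3 and C4 carry trans 3,4,5-trimethoxybenzyl groups (C7' on C3, C7 on C4). This is the imprint of an electrophile at C3 and a nucleophile at C4 of a C3=C4 butenolide.
- **Forward:** the lactone, the only non-aromatic ring, exists from step 1 (furfural photo-oxygenation, then the menthol acetal). Both aryl arms are attached to it in one flask, and it is opened and reclosed once, in the last step.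
- **Stereochemistry:** l-menthol delivers the crystalline 5R acetal. C5 sends the nucleophile anti (4R) and C4 sends the electrophile anti (3R). C5 is finally reduced to CH2 and the auxiliary leaves.

Key step: step 5

Assumption: the SMILES string is read as the (3R,4R)-trans lactone. The numbering O1, C2 (C=O), C3, C4, C5, with C7 on C4 and C7' on C3, is used throughout.

## Route

Step 1
Reactants: 1 furfural
Product: 3 5-hydroxyfuran-2(5H)-one (racemic hemiacetal), via furfural endoperoxide 2 (not isolated)
Conditions: O2, hν (visible), methylene blue (cat.), MeOH, 15 °C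
Reagents that add atoms: oxygen, O=O
Why: Dye-sensitised photo-oxygenation, in which singlet oxygen adds across C2/C5 of the furan in a [4+2] cycloaddition and methanol strips the formyl group from endoperoxide 2, unveiling the γ-hydroxybutenolide with a racemic and configurationally labile hemiacetal carbon.

Step 2
Reactants: 3 5-hydroxyfuran-2(5H)-one; 4 l-menthol [(1R,2S,5R)-2-isopropyl-5-methylcyclohexan-1-ol]
Product: 5 (5R)-5-(l-menthyloxy)furan-2(5H)-one
Conditions: (+)-camphor-10-sulfonic acid (cat.), toluene, reflux, Dean–Stark trap; crystallisation from hexane, −20 °C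
Reagents that add atoms: none
Why: Acid-catalysed acetalisation of the pseudo-acid with removal of water gives both C5 epimers, which interconvert under the acid, so the less soluble 5R epimer should be collected by crystallisation and the re-equilibrated mother liquor cropped again (crystallisation-driven epimerisation, C5 set by the menthol auxiliary).

Step 3
Reactants: 6 3,4,5-trimethoxybenzaldehyde
Product: 7 2-(3,4,5-trimethoxyphenyl)-1,3-dithiane
Conditions: HS(CH2)3SH, BF3·OEt2 (cat.), CH2Cl2, 0 °C → rt
Reagents that add atoms: propane-1,3-dithiol, SCCCS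
Why: Lewis-acid-catalysed thioacetalisation of an aromatic aldehyde leaves the aryl methyl ethers untouched and turns the future C7 into an acyl-anion equivalent (umpolung).

Step 4
Reactants: 8 3,4,5-trimethoxybenzyl alcohol
Product: 9 3,4,5-trimethoxybenzyl bromide
Conditions: PBr3, Et2O, 0 °C
Reagents that add atoms: phosphorus tribromide, BrP(Br)Br
Why: SN2 bromination of a primary benzylic alcohol through its phosphite ester is routine, and the electron-rich, labile bromide is used freshly made.

Step 5
Reactants: 7 2-(3,4,5-trimethoxyphenyl)-1,3-dithiane; 5 (5R)-5-(l-menthyloxy)furan-2(5H)-one; 9 3,4,5-trimethoxybenzyl bromide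
Product: 12 (3R,4R,5R)-5-(l-menthyloxy)-3-(3,4,5-trimethoxybenzyl)-4-[2-(3,4,5-trimethoxyphenyl)-1,3-dithian-2-yl]oxolan-2-one, via 2-lithio-2-aryl-1,3-dithiane 10 (not isolated), via lithium enolate 11 (not isolated)
Conditions: 7, n-BuLi, THF, −30 °C; 5, −78 °C; 9, DMPU, −78 °C → rt; aq NH4Cl
Reagents that add atoms: none
Why: Deprotonation of 7 gives the aryl- and sulfur-stabilised carbanion 10, which attacks C4 of 5 in a Michael addition to give lithium enolate 11, and 11 is C-benzylated at C3 by bromide 9 in an SN2 step, so C4–C7 and C3–C7' form in one flask and no ring closes. The closest known reaction type is the tandem conjugate addition–enolate alkylation of acyl-anion equivalents on butenolides and 5-alkoxyfuran-2(5H)-ones. C4 is controlled by the C5 menthyloxy group, which covers one face of the flat ring so that 10 enters anti to it (5R leads to 4R). C3 is controlled by the very large dithianyl group now on C4, which sends 9 to the opposite face of the enolate (3R, 3,4-trans). The step needs 1,4- over 1,2-addition, secured by the soft delocalised anion and the weakly electrophilic lactone carbonyl, and C- over O-alkylation, secured by the soft benzylic bromide and the lithium counter-ion. DMPU loosens the enolate aggregate so that alkylation should outrun proton exchange and retro-Michael cleavage.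

Step 6
Reactants: 12 (3R,4R,5R)-5-(l-menthyloxy)-3-(3,4,5-trimethoxybenzyl)-4-[2-(3,4,5-trimethoxyphenyl)-1,3-dithian-2-yl]oxolan-2-one
Product: 13 (3R,4R,5R)-5-(l-menthyloxy)-3,4-bis(3,4,5-trimethoxybenzyl)oxolan-2-one
Conditions: Raney Ni (W-2, washed neutral, excess), EtOH–THF, reflux
Reagents that add atoms: none
Why: Mozingo-type reductive desulfurisation cleaves both benzylic C–S bonds and leaves C7 as a methylene, while lactone, acetal, aryl ethers and the C3, C4 and C5 stereocentres take no part; clearing the bulky dithiane first also opens access to the lactone carbonyl for step 7.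

Step 7
Reactants: 13 (3R,4R,5R)-5-(l-menthyloxy)-3,4-bis(3,4,5-trimethoxybenzyl)oxolan-2-one
Product: 17 (3R,4R)-3,4-bis(3,4,5-trimethoxybenzyl)oxolan-2-one [(−)-cubebininolide], via potassium aldehyde carboxylate 14 (not isolated), via potassium hydroxy carboxylate 15 (not isolated), via hydroxy acid 16 (not isolated)
Conditions: NaBH4, KOH, EtOH–H2O, 0 °C → rt; then 2 M HCl to pH 1, rt
Reagents that add atoms: potassium hydroxide, [K+].[OH-] (its oxygen enters the carboxylate of 14–16; one carboxyl oxygen leaves again as water on lactonisation)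
Why: Saponification of the pseudo-ester releases menthol and unmasks C5 as aldehyde 14, borohydride reduces it at once to 15, and acidification closes hydroxy acid 16 by 5-exo-trig lactonisation, with C3 and C4 carried through unchanged because the aldehyde should be reduced faster than it enolises.

## Compound list

1 | furfural | O=Cc1ccco1 | starting material
2 | furfural 2,5-endoperoxide (2,3,7-trioxabicyclo[2.2.1]hept-5-ene-1-carbaldehyde, racemic) | O=CC12OOC(C=C1)O2 | intermediate
3 | 5-hydroxyfuran-2(5H)-one (racemic) | OC1OC(=O)C=C1 | intermediate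
4 | l-menthol, (1R,2S,5R)-2-isopropyl-5-methylcyclohexan-1-ol | CC(C)[C@@H]1CC[C@@H](C)C[C@H]1O | starting material
5 | (5R)-5-(l-menthyloxy)furan-2(5H)-one | CC(C)[C@@H]1CC[C@@H](C)C[C@H]1O[C@@H]1OC(=O)C=C1 | intermediate
6 | 3,4,5-trimethoxybenzaldehyde | COc1cc(C=O)cc(OC)c1OC | starting material
7 | 2-(3,4,5-trimethoxyphenyl)-1,3-dithiane | COc1cc(C2SCCCS2)cc(OC)c1OC | intermediate
8 | 3,4,5-trimethoxybenzyl alcohol | COc1cc(CO)cc(OC)c1OC | starting material
9 | 3,4,5-trimethoxybenzyl bromide | COc1cc(CBr)cc(OC)c1OC | intermediate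
10 | 2-lithio-2-(3,4,5-trimethoxyphenyl)-1,3-dithiane | COc1cc(C2([Li])SCCCS2)cc(OC)c1OC | intermediate
11 | lithium (4R,5R)-5-(l-menthyloxy)-4-[2-(3,4,5-trimethoxyphenyl)-1,3-dithian-2-yl]-4,5-dihydrofuran-2-olate | CC(C)[C@@H]1CC[C@@H](C)C[C@H]1O[C@@H]1OC(O[Li])=C[C@H]1C1(c2cc(OC)c(OC)c(OC)c2)SCCCS1 | intermediate
12 | (3R,4R,5R)-5-(l-menthyloxy)-3-(3,4,5-trimethoxybenzyl)-4-[2-(3,4,5-trimethoxyphenyl)-1,3-dithian-2-yl]oxolan-2-one (all-trans) | CC(C)[C@@H]1CC[C@@H](C)C[C@H]1O[C@@H]1OC(=O)[C@H](Cc2cc(OC)c(OC)c(OC)c2)[C@H]1C1(c2cc(OC)c(OC)c(OC)c2)SCCCS1 | intermediate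
13 | (3R,4R,5R)-5-(l-menthyloxy)-3,4-bis(3,4,5-trimethoxybenzyl)oxolan-2-one | CC(C)[C@@H]1CC[C@@H](C)C[C@H]1O[C@@H]1OC(=O)[C@H](Cc2cc(OC)c(OC)c(OC)c2)[C@H]1Cc1cc(OC)c(OC)c(OC)c1 | intermediate
14 | potassium (2R,3R)-4-oxo-2,3-bis(3,4,5-trimethoxybenzyl)butanoate | COc1cc(C[C@@H](C=O)[C@@H](Cc2cc(OC)c(OC)c(OC)c2)C(=O)[O-])cc(OC)c1OC.[K+] | intermediate
15 | potassium (2R,3R)-4-hydroxy-2,3-bis(3,4,5-trimethoxybenzyl)butanoate | COc1cc(C[C@@H](CO)[C@@H](Cc2cc(OC)c(OC)c(OC)c2)C(=O)[O-])cc(OC)c1OC.[K+] | intermediate
16 | (2R,3R)-4-hydroxy-2,3-bis(3,4,5-trimethoxybenzyl)butanoic acid | COc1cc(C[C@@H](CO)[C@@H](Cc2cc(OC)c(OC)c(OC)c2)C(=O)O)cc(OC)c1OC | intermediate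
17 | (−)-cubebininolide, (3R,4R)-3,4-bis(3,4,5-trimethoxybenzyl)oxolan-2-one | COc1cc(C[C@H]2COC(=O)[C@@H]2Cc2cc(OC)c(OC)c(OC)c2)cc(OC)c1OC | target

## Step count and risks

Total step count: 7. Longest linear sequence: 5 steps (1, 2, 5, 6, 7).

**Step 5 is the most exposed.** C-benzylation of the congested enolate may be slow, so that proton exchange and retro-Michael fragmentation compete as the mixture warms.
- The fallback sets out from enolate 11, made from 7 and 5 as in step 5.
- It keeps the three-component format but raises the oxidation level of the electrophile. The enolate is intercepted at −78 °C by aldehyde 6, a much faster partner, in a tandem Michael–aldol reaction.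
- This should give (3S,4R,5R)-3-[hydroxy(3,4,5-trimethoxyphenyl)methyl]-5-(l-menthyloxy)-4-[2-(3,4,5-trimethoxyphenyl)-1,3-dithian-2-yl]oxolan-2-one F1. The ring has the same 3,4-trans, 4,5-trans arrangement, and the product is a mixture at the carbinol carbon only.
- Neutral Raney Ni in EtOH then removes the sulfur to give (3S,4R,5R)-3-[hydroxy(3,4,5-trimethoxyphenyl)methyl]-5-(l-menthyloxy)-4-(3,4,5-trimethoxybenzyl)oxolan-2-one F2.
- Hydrogenolysis of the electron-rich benzylic alcohol (H2, Pd/C, AcOH) erases the carbinol centre, and the route is rejoined at 13.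

**Step 7 comes second.** C4 may epimerise while the aldehyde exists in alkaline medium, and hydride may attack the lactone carbonyl in competition with saponification.
- The fallback sets out from 13. LiAlH4 in THF at 0 °C takes both C2 and C5 to the alcohol level and frees menthol, giving (2R,3R)-2,3-bis(3,4,5-trimethoxybenzyl)butane-1,4-diol F3.
- Because the two aryl groups are identical, this diol is C2-symmetric and its hydroxymethyl groups are homotopic.
- Oxidative lactonisation (TEMPO cat., PhI(OAc)2, CH2Cl2, rt) through (3R,4R)-3,4-bis(3,4,5-trimethoxybenzyl)oxolan-2-ol F4 can therefore give only one lactone. The route is rejoined at 17.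

**Step 6 comes third.** Hydrogenolysis of the C–S bonds at the crowded benzylic carbon may stall, the activity of the nickel varies from batch to batch, and material may be lost by adsorption.
- The fallback sets out from 12 and removes the sulfur by hydrolysis instead of reduction. HgO and BF3·OEt2 in aqueous THF should give (3R,4R,5R)-5-(l-menthyloxy)-4-(3,4,5-trimethoxybenzoyl)-3-(3,4,5-trimethoxybenzyl)oxolan-2-one F5.
- The all-trans arrangement of F5 is also the thermodynamically preferred one at the now enolisable C4.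
- Hydrogenolysis of the electron-rich aryl ketone (H2, Pd/C, AcOH, trace HClO4) then follows. It passes through (3R,4S,5R)-4-[hydroxy(3,4,5-trimethoxyphenyl)methyl]-5-(l-menthyloxy)-3-(3,4,5-trimethoxybenzyl)oxolan-2-one F6, which should be consumed as it forms.
- This delivers the C7 methylene, and the route is rejoined at 13.

## Further compounds

F1 | step 5 | (3S,4R,5R)-3-[hydroxy(3,4,5-trimethoxyphenyl)methyl]-5-(l-menthyloxy)-4-[2-(3,4,5-trimethoxyphenyl)-1,3-dithian-2-yl]oxolan-2-one (carbinol epimers) | CC(C)[C@@H]1CC[C@@H](C)C[C@H]1O[C@@H]1OC(=O)[C@H](C(O)c2cc(OC)c(OC)c(OC)c2)[C@H]1C1(c2cc(OC)c(OC)c(OC)c2)SCCCS1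
F2 | step 5 | (3S,4R,5R)-3-[hydroxy(3,4,5-trimethoxyphenyl)methyl]-5-(l-menthyloxy)-4-(3,4,5-trimethoxybenzyl)oxolan-2-one (carbinol epimers) | CC(C)[C@@H]1CC[C@@H](C)C[C@H]1O[C@@H]1OC(=O)[C@H](C(O)c2cc(OC)c(OC)c(OC)c2)[C@H]1Cc1cc(OC)c(OC)c(OC)c1
F3 | step 7 | (2R,3R)-2,3-bis(3,4,5-trimethoxybenzyl)butane-1,4-diol | COc1cc(C[C@@H](CO)[C@@H](Cc2cc(OC)c(OC)c(OC)c2)CO)cc(OC)c1OC
F4 | step 7 | (3R,4R)-3,4-bis(3,4,5-trimethoxybenzyl)oxolan-2-ol (anomers) | COc1cc(C[C@H]2COC(O)[C@@H]2Cc2cc(OC)c(OC)c(OC)c2)cc(OC)c1OC
F5 | step 6 | (3R,4R,5R)-5-(l-menthyloxy)-4-(3,4,5-trimethoxybenzoyl)-3-(3,4,5-trimethoxybenzyl)oxolan-2-one | CC(C)[C@@H]1CC[C@@H](C)C[C@H]1O[C@@H]1OC(=O)[C@H](Cc2cc(OC)c(OC)c(OC)c2)[C@H]1C(=O)c1cc(OC)c(OC)c(OC)c1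
F6 | step 6 | (3R,4S,5R)-4-[hydroxy(3,4,5-trimethoxyphenyl)methyl]-5-(l-menthyloxy)-3-(3,4,5-trimethoxybenzyl)oxolan-2-one (carbinol epimers) | CC(C)[C@@H]1CC[C@@H](C)C[C@H]1O[C@@H]1OC(=O)[C@H](Cc2cc(OC)c(OC)c(OC)c2)[C@H]1C(O)c1cc(OC)c(OC)c(OC)c1
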